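**Retrosynthetic overview** (azulene numbering of the target: C1–OH, C3(OH)(iPr), C3a–H, C4–O-aroyl, C6(Me)=C7, C8a–Me)
1. Last cuts: the two silyl ethers, the C4 ester (Steglich), and the C4 carbinol, which goes back to a C4 ketone reduced under direction by the C3 hydroxyl.
2. Seven-membered ring, closed last: ring-closing metathesis at C6=C7 between an allyl group on C8a and a 2-methylallyl ketone at C4.
3. Five-membered ring, closed before it: the C3–C3a bond is made by nucleophile-catalysed aldol-lactonisation of an acyclic keto acid (C3 isopropyl ketone, C4 carboxyl); this sets C3 and C3a and stores C4 as a strained β-lactone.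
4. Enabling feature: the C3 tertiary carbinol (five-membered ring) and the C4 oxygen (seven-membered ring) are 1,3-related across the single methine C3a, an aldol pattern with C3a as the enolisable carbon; the cis C8a-methyl/C1-oxygen pair steers the closure.
5. Keto acid: oxidative cleavage of the C3=C4 bond of a cyclohexene whose ring (C8a, C1, C2, C3, C4, C3a) with its methyl, oxygen and isopropyl groups is carvacrol (Birch reduction; Pd-catalysed asymmetric allylation for C8a; oxazaborolidine reduction for C1). Ring order: carvacrol ring (opened), then five-membered ring, then seven-membered ring.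

Key step: step 8

Remark: the facial sense of the palladium allylation with (S)-t-BuPHOX and of the (S)-oxazaborolidine reduction is assigned by analogy with 2-methylcyclohexanone enolates and with ketones that carry one fully substituted α-carbon; epoxide 7 is a mixture of two diastereomers, both of which give 8.

**Route**

Step 1
Reactants: 1 carvacrol (5-isopropyl-2-methylphenol)
Product: 2 tert-butyl(5-isopropyl-2-methylphenoxy)dimethylsilane
Conditions: TBSCl, imidazole, DMF, 23 °C
Reagents that add atoms: tert-butyldimethylsilyl chloride, CC(C)(C)[Si](C)(C)Cl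
Why: Imidazole-promoted O-silylation of the phenol gives the aryl silyl ether that the Birch reduction turns into a regiodefined silyl enol ether.

Step 2
Reactants: 2 tert-butyl(5-isopropyl-2-methylphenoxy)dimethylsilane
Product: 3 tert-butyl[(5-isopropyl-2-methylcyclohexa-1,4-dien-1-yl)oxy]dimethylsilane
Conditions: Li, NH3(l)/THF, t-BuOH, −78 to −33 °C; then solid NH4Cl
Reagents that add atoms: none
Why: Birch reduction of an aryl silyl ether should protonate the two unsubstituted ring carbons ortho and meta to oxygen, so that oxygen, methyl and isopropyl all stay on double bonds and the enol ether double bond points to the methyl-bearing carbon.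

Step 3
Reactants: 3 tert-butyl[(5-isopropyl-2-methylcyclohexa-1,4-dien-1-yl)oxy]dimethylsilane
Product: 4 (R)-6-allyl-3-isopropyl-6-methylcyclohex-3-en-1-one
Conditions: diallyl carbonate, Pd2(dba)3 (2.5 mol %), (S)-t-BuPHOX (6.25 mol %), tetrabutylammonium difluorotriphenylsilicate Bu4N[Ph3SiF2] (35 mol %), THF, 25 °C
Reagents that add atoms: diallyl carbonate, C=CCOC(=O)OCC=C
Why: Palladium-catalysed decarboxylative asymmetric allylic alkylation (Tsuji allylation) of a silyl enol ether: fluoride and then allyl alkoxide unmask the tetrasubstituted enolate regiospecifically, and the (S)-ligand/allylpalladium complex should alkylate the face that gives the R quaternary centre (the spatial arrangement of (S)-2-allyl-2-methylcyclohexanone; only the CIP ranking differs).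

Step 4
Reactants: 4 (R)-6-allyl-3-isopropyl-6-methylcyclohex-3-en-1-one
Product: 5 (1R,6R)-6-allyl-3-isopropyl-6-methylcyclohex-3-en-1-ol
Conditions: (S)-2-methyl-CBS-oxazaborolidine (20 mol %), catecholborane, toluene, −78 °C
Reagents that add atoms: none
Why: Corey–Bakshi–Shibata reduction under catalyst control (quaternary α-carbon as the large flank, CH2 as the small one) should give the 1R carbinol with OH cis to methyl; catecholborane spares the alkenes, and the diastereomer arising from the minor enantiomer of 4 is removed by chromatography.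

Step 5
Reactants: 5 (1R,6R)-6-allyl-3-isopropyl-6-methylcyclohex-3-en-1-ol
Product: 6 tert-butyl{[(1R,6R)-6-allyl-3-isopropyl-6-methylcyclohex-3-en-1-yl]oxy}dimethylsilane
Conditions: TBSOTf, 2,6-lutidine, CH2Cl2, 0 °C
Reagents that add atoms: tert-butyldimethylsilyl triflate, CC(C)(C)[Si](C)(C)OS(=O)(=O)C(F)(F)F
Why: Silyl triflate silylation of a hindered secondary alcohol; the bulky ether later prevents γ-lactonisation and serves as the pseudo-equatorial control group of the key step.

Step 6
Reactants: 6 tert-butyl{[(1R,6R)-6-allyl-3-isopropyl-6-methylcyclohex-3-en-1-yl]oxy}dimethylsilane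
Product: 8 (3R,4R)-3-allyl-4-[(tert-butyldimethylsilyl)oxy]-3,7-dimethyl-6-oxooctanal, via epoxide 7 (not isolated)
Conditions: mCPBA (1.05 equiv), CH2Cl2, 0 °C; solvent changed to THF/H2O, then H5IO6, 0 to 23 °C
Reagents that add atoms: mCPBA, OOC(=O)c1cccc(Cl)c1; periodic acid H5IO6, OI(=O)(O)(O)(O)O
Why: Prilezhaev epoxidation should select the electron-rich trisubstituted ring alkene over the terminal allyl group, and periodic acid then opens the epoxide and cleaves the glycol (Malaprade cleavage) to the isopropyl ketone and the aldehyde.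

Step 7
Reactants: 8 (3R,4R)-3-allyl-4-[(tert-butyldimethylsilyl)oxy]-3,7-dimethyl-6-oxooctanal
Product: 9 (3R,4R)-3-allyl-4-[(tert-butyldimethylsilyl)oxy]-3,7-dimethyl-6-oxooctanoic acid
Conditions: NaClO2, NaH2PO4, 2-methyl-2-butene, t-BuOH/H2O, 23 °C
Reagents that add atoms: sodium chlorite NaClO2, [Na+].[O-]Cl=O
Why: Pinnick oxidation converts only the aldehyde to the acid, the alkene scavenger protecting the allyl group from hypochlorite.

Step 8
Reactants: 9 (3R,4R)-3-allyl-4-[(tert-butyldimethylsilyl)oxy]-3,7-dimethyl-6-oxooctanoic acid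
Product: 10 (1R,2R,3R,5R)-2-allyl-3-[(tert-butyldimethylsilyl)oxy]-5-isopropyl-2-methyl-6-oxabicyclo[3.2.0]heptan-7-one
Conditions: TsCl, 4-pyrrolidinopyridine, iPr2NEt, CH2Cl2, 23 °C, slow addition of 9
Reagents that add atoms: none
Why: TsCl turns the acid into a mixed anhydride, 4-pyrrolidinopyridine gives the acylpyridinium ion, and iPr2NEt removes a proton from its α-CH2 (the future C3a) to give a pyridinium enolate that adds to the isopropyl ketone, after which the tertiary alkoxide attacks the acylpyridinium carbon and expels the promoter. The closest known reaction type is the nucleophile-catalysed aldol-lactonisation of keto acids to cyclopentane-fused β-lactones. The cyclopentane closes by 5-(enolexo)-exo-trig C–C bond formation (C3–C3a) and the β-lactone by 4-exo-trig acyl substitution, the irreversible lactonisation pulling the crowded, otherwise reversible ketone aldol forward. C3 and C3a are tied together because only the aldolate with the alkoxide syn to the acyl group can lactonise, which puts the C3 oxygen and the C4 carbonyl cis and the isopropyl group trans to it; relative to the existing centres, a chair-like closure with the silyloxy group (future C1) and the allyl group (future C8a) pseudo-equatorial and the methyl pseudo-axial should place the new C–O bond cis to the silyloxy and methyl groups. The step needs chemoselective enolisation at the acid α-carbon rather than the ketone α-carbons, secured by the acidity of the acylpyridinium under an amine base, and this face selectivity, secured by the cis methyl/silyloxy pair, which would clash with the isopropyl group in the other diastereomer.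

Step 9
Reactants: 10 (1R,2R,3R,5R)-2-allyl-3-[(tert-butyldimethylsilyl)oxy]-5-isopropyl-2-methyl-6-oxabicyclo[3.2.0]heptan-7-one
Product: 11 (1R,2R,3R,5R)-2-allyl-3-[(tert-butyldimethylsilyl)oxy]-5-hydroxy-5-isopropyl-N-methoxy-N,2-dimethylcyclopentane-1-carboxamide
Conditions: MeNH(OMe)·HCl, AlMe3, CH2Cl2, 0 to 23 °C
Reagents that add atoms: N,O-dimethylhydroxylamine hydrochloride, CNOC.Cl
Why: Weinreb aminolysis with an aluminium amide, driven by the strain of the β-lactone (acyl C–O cleavage), frees the tertiary C3 hydroxyl without touching a stereocentre.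

Step 10
Reactants: 11 (1R,2R,3R,5R)-2-allyl-3-[(tert-butyldimethylsilyl)oxy]-5-hydroxy-5-isopropyl-N-methoxy-N,2-dimethylcyclopentane-1-carboxamide
Product: 12 1-[(1R,2R,3R,5R)-2-allyl-3-[(tert-butyldimethylsilyl)oxy]-5-hydroxy-5-isopropyl-2-methylcyclopentyl]-3-methylbut-3-en-1-one
Conditions: 2-methylallylmagnesium chloride CH2=C(CH3)CH2MgCl (3 equiv), THF, −78 to −20 °C; pH 7 phosphate buffer at −78 °C
Reagents that add atoms: 2-methylallylmagnesium chloride, CC(=C)C[Mg]Cl
Why: Grignard addition to a Weinreb amide stops at the chelated tetrahedral intermediate, allylic Grignard reagents add even to hindered acyl groups, and the cold buffered quench should keep the β,γ-unsaturated ketone out of conjugation.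

Step 11
Reactants: 12 1-[(1R,2R,3R,5R)-2-allyl-3-[(tert-butyldimethylsilyl)oxy]-5-hydroxy-5-isopropyl-2-methylcyclopentyl]-3-methylbut-3-en-1-one
Product: 13 (1R,3R,3aR,8aR)-1-[(tert-butyldimethylsilyl)oxy]-3-hydroxy-3-isopropyl-6,8a-dimethyl-2,3,3a,5,8,8a-hexahydroazulen-4(1H)-one
Conditions: second-generation Grubbs catalyst RuCl2(=CHPh)(H2IMes)(PCy3) (5 mol %), 1,4-benzoquinone (10 mol %), CH2Cl2 (5 mM), 40 °C
Reagents that add atoms: none
Why: Ring-closing metathesis of the allyl and 2-methylallyl groups, which are trans on the cyclopentane, should close the trans-fused seven-membered ring with the trisubstituted C6=C7 alkene, benzoquinone suppressing double-bond migration.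

Step 12
Reactants: 13 (1R,3R,3aR,8aR)-1-[(tert-butyldimethylsilyl)oxy]-3-hydroxy-3-isopropyl-6,8a-dimethyl-2,3,3a,5,8,8a-hexahydroazulen-4(1H)-one
Product: 14 (1R,3R,3aS,4S,8aR)-1-[(tert-butyldimethylsilyl)oxy]-3-isopropyl-6,8a-dimethyl-1,2,3,3a,4,5,8,8a-octahydroazulene-3,4-diol
Conditions: Me4NBH(OAc)3, MeCN/AcOH (1:1), −30 to −10 °C
Reagents that add atoms: none
Why: Evans–Saksena hydroxyl-directed reduction: the ring holds the C4 carbonyl oxygen nearly eclipsed with the C3a–C3 bond, so the acetoxyborohydride bound to the C3 oxygen should deliver hydride to the face on which that oxygen sits and give the 4S alcohol, anti to C3–OH across C3a.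

Step 13
Reactants: 15 4-hydroxybenzoic acid
Product: 17 4-[(tert-butyldimethylsilyl)oxy]benzoic acid, via silyl ester 16 (not isolated)
Conditions: TBSCl (2.2 equiv), imidazole, DMF, 23 °C; then AcOH/THF/H2O, 23 °C
Reagents that add atoms: tert-butyldimethylsilyl chloride, CC(C)(C)[Si](C)(C)Cl
Why: Exhaustive silylation followed by selective hydrolysis of the labile silyl ester leaves the aryl silyl ether, which is stable to aqueous acetic acid.

Step 14
Reactants: 14 (1R,3R,3aS,4S,8aR)-1-[(tert-butyldimethylsilyl)oxy]-3-isopropyl-6,8a-dimethyl-1,2,3,3a,4,5,8,8a-octahydroazulene-3,4-diol; 17 4-[(tert-butyldimethylsilyl)oxy]benzoic acid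
Product: 18 (1R,3R,3aS,4S,8aR)-1-[(tert-butyldimethylsilyl)oxy]-3-hydroxy-3-isopropyl-6,8a-dimethyl-1,2,3,3a,4,5,8,8a-octahydroazulen-4-yl 4-[(tert-butyldimethylsilyl)oxy]benzoate
Conditions: DCC, DMAP, CH2Cl2, 23 °C
Reagents that add atoms: none
Why: Steglich esterification acylates the secondary C4 hydroxyl with retention, the tertiary C3 hydroxyl being inert under these conditions.

Step 15
Reactants: 18 (1R,3R,3aS,4S,8aR)-1-[(tert-butyldimethylsilyl)oxy]-3-hydroxy-3-isopropyl-6,8a-dimethyl-1,2,3,3a,4,5,8,8a-octahydroazulen-4-yl 4-[(tert-butyldimethylsilyl)oxy]benzoate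
Product: 19 (1R,3R,3aS,4S,8aR)-1,3-dihydroxy-3-isopropyl-6,8a-dimethyl-1,2,3,3a,4,5,8,8a-octahydroazulen-4-yl 4-hydroxybenzoate
Conditions: HF·pyridine, THF/pyridine, 0 to 23 °C
Reagents that add atoms: none
Why: Fluoride-induced desilylation removes the aryl and the hindered alkyl silyl ether in one operation, and the ester, tertiary alcohol and alkene should survive buffered HF.

**Compound list**
1 | carvacrol (5-isopropyl-2-methylphenol) | Cc1ccc(C(C)C)cc1O | starting material
2 | tert-butyl(5-isopropyl-2-methylphenoxy)dimethylsilane | Cc1ccc(C(C)C)cc1O[Si](C)(C)C(C)(C)C | intermediate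
3 | tert-butyl[(5-isopropyl-2-methylcyclohexa-1,4-dien-1-yl)oxy]dimethylsilane | CC1=C(O[Si](C)(C)C(C)(C)C)CC(C(C)C)=CC1 | intermediate
4 | (R)-6-allyl-3-isopropyl-6-methylcyclohex-3-en-1-one | C=CC[C@@]1(C)C(=O)CC(C(C)C)=CC1 | intermediate
5 | (1R,6R)-6-allyl-3-isopropyl-6-methylcyclohex-3-en-1-ol (OH cis to methyl) | C=CC[C@@]1(C)[C@H](O)CC(C(C)C)=CC1 | intermediate
6 | tert-butyl{[(1R,6R)-6-allyl-3-isopropyl-6-methylcyclohex-3-en-1-yl]oxy}dimethylsilane | C=CC[C@@]1(C)[C@H](O[Si](C)(C)C(C)(C)C)CC(C(C)C)=CC1 | intermediate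
7 | tert-butyl{[(3R,4R)-4-allyl-1-isopropyl-4-methyl-7-oxabicyclo[4.1.0]heptan-3-yl]oxy}dimethylsilane (epoxide of 6, both epoxide diastereomers, not isolated) | C=CC[C@@]1(C)[C@H](O[Si](C)(C)C(C)(C)C)CC2(C(C)C)OC2C1 | intermediate
8 | (3R,4R)-3-allyl-4-[(tert-butyldimethylsilyl)oxy]-3,7-dimethyl-6-oxooctanal | C=CC[C@](C)(CC=O)[C@H](O[Si](C)(C)C(C)(C)C)CC(=O)C(C)C | intermediate
9 | (3R,4R)-3-allyl-4-[(tert-butyldimethylsilyl)oxy]-3,7-dimethyl-6-oxooctanoic acid | C=CC[C@](C)(CC(=O)O)[C@H](O[Si](C)(C)C(C)(C)C)CC(=O)C(C)C | intermediate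
10 | (1R,2R,3R,5R)-2-allyl-3-[(tert-butyldimethylsilyl)oxy]-5-isopropyl-2-methyl-6-oxabicyclo[3.2.0]heptan-7-one | C=CC[C@@]1(C)[C@H](O[Si](C)(C)C(C)(C)C)C[C@]2(C(C)C)OC(=O)[C@H]12 | intermediate
11 | (1R,2R,3R,5R)-2-allyl-3-[(tert-butyldimethylsilyl)oxy]-5-hydroxy-5-isopropyl-N-methoxy-N,2-dimethylcyclopentane-1-carboxamide | C=CC[C@@]1(C)[C@H](O[Si](C)(C)C(C)(C)C)C[C@@](O)(C(C)C)[C@@H]1C(=O)N(C)OC | intermediate
12 | 1-[(1R,2R,3R,5R)-2-allyl-3-[(tert-butyldimethylsilyl)oxy]-5-hydroxy-5-isopropyl-2-methylcyclopentyl]-3-methylbut-3-en-1-one | C=CC[C@@]1(C)[C@H](O[Si](C)(C)C(C)(C)C)C[C@@](O)(C(C)C)[C@@H]1C(=O)CC(C)=C | intermediate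
13 | (1R,3R,3aR,8aR)-1-[(tert-butyldimethylsilyl)oxy]-3-hydroxy-3-isopropyl-6,8a-dimethyl-2,3,3a,5,8,8a-hexahydroazulen-4(1H)-one | CC1=CC[C@@]2(C)[C@H](O[Si](C)(C)C(C)(C)C)C[C@@](O)(C(C)C)[C@@H]2C(=O)C1 | intermediate
14 | (1R,3R,3aS,4S,8aR)-1-[(tert-butyldimethylsilyl)oxy]-3-isopropyl-6,8a-dimethyl-1,2,3,3a,4,5,8,8a-octahydroazulene-3,4-diol | CC1=CC[C@@]2(C)[C@H](O[Si](C)(C)C(C)(C)C)C[C@@](O)(C(C)C)[C@@H]2[C@@H](O)C1 | intermediate
15 | 4-hydroxybenzoic acid | OC(=O)c1ccc(O)cc1 | starting material
16 | tert-butyldimethylsilyl 4-[(tert-butyldimethylsilyl)oxy]benzoate (not isolated) | CC(C)(C)[Si](C)(C)OC(=O)c1ccc(O[Si](C)(C)C(C)(C)C)cc1 | intermediate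
17 | 4-[(tert-butyldimethylsilyl)oxy]benzoic acid | OC(=O)c1ccc(O[Si](C)(C)C(C)(C)C)cc1 | intermediate
18 | (1R,3R,3aS,4S,8aR)-1-[(tert-butyldimethylsilyl)oxy]-3-hydroxy-3-isopropyl-6,8a-dimethyl-1,2,3,3a,4,5,8,8a-octahydroazulen-4-yl 4-[(tert-butyldimethylsilyl)oxy]benzoate | CC1=CC[C@@]2(C)[C@H](O[Si](C)(C)C(C)(C)C)C[C@@](O)(C(C)C)[C@@H]2[C@@H](OC(=O)c2ccc(O[Si](C)(C)C(C)(C)C)cc2)C1 | intermediate
19 | (1R,3R,3aS,4S,8aR)-1,3-dihydroxy-3-isopropyl-6,8a-dimethyl-1,2,3,3a,4,5,8,8a-octahydroazulen-4-yl 4-hydroxybenzoate | CC1=CC[C@@]2(C)[C@H](O)C[C@@](O)(C(C)C)[C@@H]2[C@@H](OC(=O)c2ccc(O)cc2)C1 | target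

**Step count and risks**

Total step count: 15. Longest linear sequence: 14 (steps 1–12, 14 and 15).

Steps most likely to fail:

Step 8. The aldol addition to the hindered isopropyl ketone may be too slow, so that the activated acid is consumed in other ways, or the closure may show too little preference for the face syn to the silyloxy group. The fallback sets out from 8 and comes back at 11. Keto aldehyde 8 is cyclised by enamine catalysis (pyrrolidine/AcOH, CH2Cl2, 0 °C; reversible 5-enolexo aldolisation through the same chair) to (1R,2R,3R,5R)-2-allyl-3-[(tert-butyldimethylsilyl)oxy]-5-hydroxy-5-isopropyl-2-methylcyclopentane-1-carbaldehyde F1. Pinnick oxidation (NaClO2, NaH2PO4, 2-methyl-2-butene) then gives (1R,2R,3R,5R)-2-allyl-3-[(tert-butyldimethylsilyl)oxy]-5-hydroxy-5-isopropyl-2-methylcyclopentane-1-carboxylic acid F2, and amide coupling with MeNH(OMe)·HCl (EDC·HCl, HOBt, iPr2NEt) returns to 11.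

Step 3. Fluoride turnover of the hindered silyl enol ether may be incomplete, proton transfer from the acidic allylic α'-CH2 of the product to free enolate may erode regiocontrol or cause over-allylation, and enantioselectivity may fall short. The fallback sets out from 3 and comes back at 5. Enol ether 3 is cleaved with a stoichiometric fluoride source (benzyltrimethylammonium fluoride, THF, −78 °C) in the presence of allyl bromide (regiospecific alkylation of the ammonium enolate) to racemic 6-allyl-3-isopropyl-6-methylcyclohex-3-en-1-one F3. The catalyst-controlled reduction of step 4 then converts the two enantiomers into the diastereomers 5 and (1R,6S)-6-allyl-3-isopropyl-6-methylcyclohex-3-en-1-ol F4, which are separated by chromatography, and the route continues from 5.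

Step 12. Exchange of the tertiary C3 hydroxyl onto boron may be slow, so that external hydride attack erodes facial selectivity, and the C6=C7 bond may drift into conjugation in acetic acid. The fallback sets out from 13 and comes back at 18. Ketone 13 is reduced without direction (NaBH4, CeCl3·7H2O, MeOH, −78 °C), and the resulting (1R,3R,3aS,4R,8aR)-1-[(tert-butyldimethylsilyl)oxy]-3-isopropyl-6,8a-dimethyl-1,2,3,3a,4,5,8,8a-octahydroazulene-3,4-diol F5 is esterified with 17 under Mitsunobu conditions (PPh3, DIAD, toluene, 0 °C) with inversion at C4 to give 18. Any 4S alcohol 14 formed alongside is acylated as in step 14, so both epimers converge on 18.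

**Further compounds**
F1 | step 8 | (1R,2R,3R,5R)-2-allyl-3-[(tert-butyldimethylsilyl)oxy]-5-hydroxy-5-isopropyl-2-methylcyclopentane-1-carbaldehyde | C=CC[C@@]1(C)[C@H](O[Si](C)(C)C(C)(C)C)C[C@@](O)(C(C)C)[C@@H]1C=O
F2 | step 8 | (1R,2R,3R,5R)-2-allyl-3-[(tert-butyldimethylsilyl)oxy]-5-hydroxy-5-isopropyl-2-methylcyclopentane-1-carboxylic acid | C=CC[C@@]1(C)[C@H](O[Si](C)(C)C(C)(C)C)C[C@@](O)(C(C)C)[C@@H]1C(O)=O
F3 | step 3 | racemic 6-allyl-3-isopropyl-6-methylcyclohex-3-en-1-one | C=CCC1(C)C(=O)CC(C(C)C)=CC1
F4 | step 3 | (1R,6S)-6-allyl-3-isopropyl-6-methylcyclohex-3-en-1-ol | C=CC[C@]1(C)[C@H](O)CC(C(C)C)=CC1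
F5 | step 12 | (1R,3R,3aS,4R,8aR)-1-[(tert-butyldimethylsilyl)oxy]-3-isopropyl-6,8a-dimethyl-1,2,3,3a,4,5,8,8a-octahydroazulene-3,4-diol | CC1=CC[C@@]2(C)[C@H](O[Si](C)(C)C(C)(C)C)C[C@@](O)(C(C)C)[C@@H]2[C@H](O)C1
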